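**Retrosynthetic overview** (cyclohexene locants as in 3,5,5-trimethylcyclohex-2-en-1-yl; C7 = carbinol carbon)
1. Target 9 ← ketone 8 by Felkin–Anh hydride reduction of the C7 carbonyl (last step).
2. 8 ← cyclopropyl isopropenyl carbinol 6 + limettin 3 in one acid-triggered cascade: the cyclopropane is cleaved, the cyclohexene is closed by the bond between the ring CH2 (C4) and the gem-dimethyl carbon (C5), and the resulting cyclohexenyl cation is arylated at C1.
3. Enabling feature: C5(Me2), C6 and C1 of the cyclohexene are the cyclopropane carbons of (1R,3R)-trans-chrysanthemic acid, C7 is its carboxyl carbon and C2=C3(Me)–C4 is its isobutenyl group. The acid's carboxyl-bearing stereocentre therefore becomes C6, and the cyclopropane bond C1–C5 is the one that breaks.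
4. 6 ← aryl cyclopropyl ketone 4 (Schenck ene reaction) ← chrysanthemoyl chloride 2 + limettin 3 (Friedel–Crafts acylation).
5. Ring order: both coumarins and the cyclopropane are bought; the cyclohexene is the only ring made (step 4), at the expense of the cyclopropane.

Key step: step 4

Assumption (chemistry): carbon electrophiles attack 5,7-dimethoxycoumarin at C8, as in the C8 acylation of 5,7-dioxygenated coumarins; (+)-trans-chrysanthemic acid is taken as commercially available.

**Step 1**
Reactants: 1 (1R,3R)-trans-chrysanthemic acid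
Product: 2 (1R,3R)-trans-chrysanthemoyl chloride
Conditions: (COCl)2, DMF (cat.), CH2Cl2, 0 °C to rt
Reagents that add atoms: oxalyl chloride, ClC(=O)C(=O)Cl
Why: Acyl substitution through the Vilsmeier-type chloroiminium activation should give the acid chloride, and the cyclopropane stereocentres are safe because cyclopropyl α-hydrogens resist enolisation.

**Step 2**
Reactants: 2 (1R,3R)-trans-chrysanthemoyl chloride; 3 limettin (5,7-dimethoxycoumarin)
Product: 4 8-chrysanthemoyl-limettin (aryl cyclopropyl ketone)
Conditions: SnCl4 (2.2 equiv), 2,6-di-tert-butyl-4-methylpyridine (1.1 equiv), CH2Cl2, −40 to 0 °C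
Reagents that add atoms: none
Why: Friedel–Crafts acylation by the cyclopropyl-stabilised acylium ion should occur at C8 of limettin (ortho to two oxygens, para to the 5-methoxy group), while the hindered base removes HCl so that the isobutenyl group and the cyclopropane are not protonated; no stereocentre is formed or touched.

**Step 3**
Reactants: 4 8-chrysanthemoyl-limettin
Product: 6 cyclopropyl isopropenyl carbinol (both carbinol epimers), via allylic hydroperoxide 5 (not isolated)
Conditions: O2, tetraphenylporphyrin (cat.), white LED, CH2Cl2, 0 °C; then PPh3, 0 °C to rt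
Reagents that add atoms: dioxygen (as singlet oxygen), O=O
Why: In the Schenck ene reaction singlet oxygen should take hydrogen only from a methyl group of the trisubstituted alkene (abstraction of the cyclopropane C–H would give a strained alkylidenecyclopropane), shifting the double bond to the terminal position, and PPh3 reduces the hydroperoxide; the new carbinol centre is formed unselectively, which does not matter because it is ionised in step 4.

**Step 4**
Reactants: 6 cyclopropyl isopropenyl carbinol; 3 limettin
Product: 8 trans-(1S,6R) diaryl ketone, via cyclohexenyl cation 7 (not isolated)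
Conditions: TfOH (10 mol %), (CF3)2CHOH/CH2Cl2, 0 °C; 6 added slowly to 3 (3 equiv)
Reagents that add atoms: none
Why: Proposed new method: acid ionises the carbinol of 6 to a 1-cyclopropyl-2-methylallyl cation, whose cyclopropane bond between the allyl-bearing carbon and the gem-dimethyl carbon opens while the gem-dimethyl carbon is captured by the terminal CH2 of the allyl unit, so that the six-membered ring closes in an endo mode (the whole allyl unit ends inside the ring) and the 3-methylcyclohex-2-enyl cation 7 results, driven by loss of cyclopropane strain. The closest known reaction types are the formal homo-Nazarov cyclisation of vinyl cyclopropyl ketones and the cyclopropylcarbinyl-to-homoallyl rearrangement, followed by a Friedel–Crafts allylation of the kind that joins menthadienol and olivetol. Cation 7 should be trapped by C8 of limettin at its secondary terminus C1, which leaves the C2=C3 double bond trisubstituted. The new stereocentre C1 is controlled by the untouched C6 (the former carboxyl-bearing carbon of chrysanthemic acid): the arene enters anti to the bulky aroyl group, giving the trans 1,6-relationship, which is also the thermodynamic one. Four selectivities are needed: cleavage of the correct cyclopropane bond (secured by the tertiary cation site and by the aroyl group that deactivates the other vicinal bond), closure from the cisoid allyl cation rotamer (reachable because ionisation is reversible and only this rotamer can close), arylation at the secondary and not the tertiary terminus (the tertiary one is neopentyl-like and would give a quaternary centre), and trapping of 7 before proton loss at C6 (excess arene, non-basic fluoroalcohol medium).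

**Step 5**
Reactants: 8 trans-(1S,6R) diaryl ketone
Product: 9 IN0553
Conditions: NaBH4, CeCl3·7H2O, MeOH/THF, −20 to 0 °C
Reagents that add atoms: none
Why: Luche 1,2-reduction should reduce only the aryl ketone (coumarin lactones and the alkene are inert), and Felkin–Anh attack anti to the quaternary C5, passing the C6 hydrogen with the carbonyl oxygen on the side of C1, should set C7 as R.

**Compound list**
1 | (1R,3R)-2,2-dimethyl-3-(2-methylprop-1-en-1-yl)cyclopropane-1-carboxylic acid, (+)-trans-chrysanthemic acid | OC(=O)[C@H]1C(C)(C)[C@@H]1C=C(C)C | starting material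
2 | (1R,3R)-2,2-dimethyl-3-(2-methylprop-1-en-1-yl)cyclopropane-1-carbonyl chloride | ClC(=O)[C@H]1C(C)(C)[C@@H]1C=C(C)C | intermediate
3 | limettin, 5,7-dimethoxy-2H-chromen-2-one | COc1cc(OC)c2ccc(=O)oc2c1 | starting material
4 | 8-{[(1R,3R)-2,2-dimethyl-3-(2-methylprop-1-en-1-yl)cyclopropyl]carbonyl}-5,7-dimethoxy-2H-chromen-2-one | COc1cc(OC)c2ccc(=O)oc2c1C(=O)[C@H]1C(C)(C)[C@@H]1C=C(C)C | intermediate
5 | 8-{[(1R,3R)-3-(1-hydroperoxy-2-methylprop-2-en-1-yl)-2,2-dimethylcyclopropyl]carbonyl}-5,7-dimethoxy-2H-chromen-2-one, both epimers at the hydroperoxide carbon | COc1cc(OC)c2ccc(=O)oc2c1C(=O)[C@H]1C(C)(C)[C@@H]1C(OO)C(C)=C | intermediate (not isolated)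
6 | 8-{[(1R,3R)-3-(1-hydroxy-2-methylprop-2-en-1-yl)-2,2-dimethylcyclopropyl]carbonyl}-5,7-dimethoxy-2H-chromen-2-one, both carbinol epimers | COc1cc(OC)c2ccc(=O)oc2c1C(=O)[C@H]1C(C)(C)[C@@H]1C(O)C(C)=C | intermediate
7 | (6R)-6-(5,7-dimethoxy-2-oxo-2H-chromene-8-carbonyl)-3,5,5-trimethylcyclohex-2-en-1-ylium (allyl cation, one resonance form drawn) | [CH+]1C=C(C)CC(C)(C)[C@@H]1C(=O)c1c(OC)cc(OC)c2ccc(=O)oc12 | intermediate (not isolated)
8 | 8-[(1S,6R)-6-(5,7-dimethoxy-2-oxo-2H-chromene-8-carbonyl)-3,5,5-trimethylcyclohex-2-en-1-yl]-5,7-dimethoxy-2H-chromen-2-one | COc1cc(OC)c2ccc(=O)oc2c1[C@H]1C=C(C)CC(C)(C)[C@@H]1C(=O)c1c(OC)cc(OC)c2ccc(=O)oc12 | intermediate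
9 | IN0553, 8-[(1S,6R)-6-[(R)-hydroxy(5,7-dimethoxy-2-oxo-2H-chromen-8-yl)methyl]-3,5,5-trimethylcyclohex-2-en-1-yl]-5,7-dimethoxy-2H-chromen-2-one | COc1cc(OC)c2ccc(=O)oc2c1[C@H]1C=C(C)CC(C)(C)[C@@H]1[C@@H](O)c1c(OC)cc(OC)c2ccc(=O)oc12 | target

Total step count: 5
Longest linear sequence: 5 steps (1 → 2 → 4 → 6 → 8 → 9)

**Steps most likely to fail**

Step 4 (proposed new method). What may go wrong:
- Limettin may capture the first, acyclic allyl cation before the ring expansion.
- Proton loss at C6, from the open tertiary cation or from cation 7, would give conjugated dienones and erase the only stereocentre carried from the terpene.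
- Arylation may occur at C6 of limettin instead of C8.

Fallback with known chemistry, setting out from limettin 3 and coming back at ketone 8: Rieche formylation of 3 (Cl2CHOMe, TiCl4, CH2Cl2, then water) should give 5,7-dimethoxy-2-oxo-2H-chromene-8-carbaldehyde F1. Horner–Wadsworth–Emmons olefination of F1 with diethyl (2-methylallyl)phosphonate and LiN(SiMe3)2 should give (E)-5,7-dimethoxy-8-(3-methylbuta-1,3-dien-1-yl)-2H-chromen-2-one F2. Separately, Friedel–Crafts acylation of 3 with 3-methylbut-2-enoyl chloride (SnCl4) should give 5,7-dimethoxy-8-(3-methylbut-2-enoyl)-2H-chromen-2-one F3. A Diels–Alder reaction of diene F2 with enone F3, catalysed by a chiral oxazaborolidinium triflimide (protonated o-tolyl-CBS oxazaborolidine, the antipode chosen so that C1 forms as S), joins the aryl-bearing diene terminus to the α-carbon and the CH2 terminus to the β-carbon of the enone. Any cis adduct, the (1S,6S) ketone F4, is equilibrated at C6 with DBU to the trans ketone 8.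

Step 2. What may go wrong:
- Acylation at the wrong site of limettin.
- Lewis-acid cleavage of the methoxy group ortho to the new ketone.
- Protonation of the isobutenyl group or opening of the cyclopropane by adventitious HCl.

Fallback, setting out from 3 and coming back at 4: iodination of 3 (N-iodosuccinimide, cat. CF3CO2H, MeCN) should give 8-iodo-5,7-dimethoxy-2H-chromen-2-one F5. Zinc insertion (Zn dust, LiCl, THF) should give the lactone-tolerant (5,7-dimethoxy-2-oxo-2H-chromen-8-yl)zinc iodide F6. Negishi acylation of F6 with acid chloride 2 (Pd(PPh3)4, THF) should give ketone 4 under neutral conditions.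

Step 5. What may go wrong:
- Poor or reversed facial selectivity at the hindered carbonyl, because C1 with its aryl group competes with C5 for the role of the large substituent.
- Slow reduction that lets the coumarin lactones be attacked.

Fallback, setting out from 8 and coming back at 9: if hydride delivery favours the 7S epimer of the alcohol F7, this epimer is inverted by a Mitsunobu reaction (4-nitrobenzoic acid, PPh3, diisopropyl azodicarboxylate, THF) to the 7R 4-nitrobenzoate F8. Mild methanolysis (K2CO3, MeOH, 0 °C) then releases 9.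

**Further compounds**
F1 | step 4 | 5,7-dimethoxy-2-oxo-2H-chromene-8-carbaldehyde | COc1cc(OC)c2ccc(=O)oc2c1C=O
F2 | step 4 | (E)-5,7-dimethoxy-8-(3-methylbuta-1,3-dien-1-yl)-2H-chromen-2-one | COc1cc(OC)c2ccc(=O)oc2c1/C=C/C(C)=C
F3 | step 4 | 5,7-dimethoxy-8-(3-methylbut-2-enoyl)-2H-chromen-2-one | COc1cc(OC)c2ccc(=O)oc2c1C(=O)C=C(C)C
F4 | step 4 | 8-[(1S,6S)-6-(5,7-dimethoxy-2-oxo-2H-chromene-8-carbonyl)-3,5,5-trimethylcyclohex-2-en-1-yl]-5,7-dimethoxy-2H-chromen-2-one (cis adduct) | COc1cc(OC)c2ccc(=O)oc2c1[C@H]1C=C(C)CC(C)(C)[C@H]1C(=O)c1c(OC)cc(OC)c2ccc(=O)oc12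
F5 | step 2 | 8-iodo-5,7-dimethoxy-2H-chromen-2-one | COc1cc(OC)c2ccc(=O)oc2c1I
F6 | step 2 | (5,7-dimethoxy-2-oxo-2H-chromen-8-yl)zinc iodide | COc1cc(OC)c2ccc(=O)oc2c1[Zn]I
F7 | step 5 | 8-[(1S,6R)-6-[(S)-hydroxy(5,7-dimethoxy-2-oxo-2H-chromen-8-yl)methyl]-3,5,5-trimethylcyclohex-2-en-1-yl]-5,7-dimethoxy-2H-chromen-2-one (C7 epimer of 9) | COc1cc(OC)c2ccc(=O)oc2c1[C@H]1C=C(C)CC(C)(C)[C@@H]1[C@H](O)c1c(OC)cc(OC)c2ccc(=O)oc12
F8 | step 5 | (R)-(5,7-dimethoxy-2-oxo-2H-chromen-8-yl)[(1R,6S)-6-(5,7-dimethoxy-2-oxo-2H-chromen-8-yl)-2,2,4-trimethylcyclohex-3-en-1-yl]methyl 4-nitrobenzoate | COc1cc(OC)c2ccc(=O)oc2c1[C@H]1C=C(C)CC(C)(C)[C@@H]1[C@@H](OC(=O)c1ccc(cc1)[N+](=O)[O-])c1c(OC)cc(OC)c2ccc(=O)oc12
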